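The rate constants were drawn at random within sensible limits; the run is a simulation.

Before I judged the neighbour flask with 0.052 M of solid substrate, I wanted a number from this flask that could carry over to it.

solid substrate 0.13 M; reagent 0.143 M; time 2.5 d

    solid substrate + target → side product B (k1 = 0.27 /M/h)
    dissolved substrate + reagent → target (k2 = 0.65 /M/h)
    crystals ⇌ target, rate k3*(cs3 - [target]) while solid is left; crystals form when [target] > cs3 (cs3 = 1.9 mM, k3 = 2.9 /h)
    solid substrate ⇌ dissolved substrate, rate k4*(cs4 - [dissolved substrate]) while solid is left; crystals form when [dissolved substrate] > cs4 (cs4 = 0.067 M, k4 = 0.041 /h)
    reagent → side product A (k5 = 0.11 /h)

- how much target and crystals together there is at 2.5 d, in percent of the solid substrate charged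
- concentration of dissolved substrate in solution at 2.5 d, in percent of saturation

- percent here means solid substrate units held: one side product B counts as two
- what is said of target includes crystals
- solid substrate, crystals is a solid; its amount is given per volume of the solution
- at the start none of the solid substrate is in solution
- dissolved substrate means what is dissolved; the solid is not counted in it
- run time (flask): 2.5 d

In this flask the reagent decays to side product A at 0.11 /h, while even saturated dissolved substrate takes it at 0.0436 /h, which is slower. So I treated the decay as the large thing and reckoned the capture as a correction. With [dissolved substrate] taken as a given curve, reagent loss is pseudo-first-order. I let [reagent] fall exponentially and [dissolved substrate] rise exponentially towards 0.067 M, and integrating their product gave 15.4 mM. This capture, the reagent that becomes target before it decays, contains no charge of solid substrate.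

As a second way, I took a snapshot at the reagent's mean life of 9.09 h. There [dissolved substrate] was 20.8 mM, which gave a capture of 17.6 mM, higher than the integral. The snapshot cheats: the rising curve bends over, so its value at the mean time lies above its reagent-weighted mean of 18.2 mM. I kept the integral, as a high figure, since it counts no drain on either curve.

Against it I set the loss of dissolved target, taken as held near 1.9 mM, to solid substrate, also taken as charged: about 4.00 mM over the run. That left 8.75 % for y. The capture is not small beside 0.067 M, but the reagent's half-life of 0.26 d is shorter than the 2.5 d of the run, so I expected the capture to end early and the solid to refill the solution while it lasted; plain relaxation, a high figure, gave 91.5 % for sat.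

The forecast gave 6.2 % and 90 %, on the ground that “Reagent mostly decays on its own within about a day while the substrate dissolves slowly”. Its y was lower than mine.

This flask gave 6.65 % and 88.8 %, with reagent down to 0.030 % and side product A at 0.132 M. So 11.1 mM of reagent had gone the other way, below my capture of 15.4 mM. In the neighbour flask with 0.052 M of solid substrate, side product A also stood at 0.132 M. The same capture there is 21.3 % of its charge as read here, or 29.6 % as reckoned, and that neighbour held 20.5 % of target and crystals.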